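## Retrosynthetic overview

1. The C3–OH bond (together with C4–Br) is made last: the target comes from a spiro triene whose ring A is a 1-methylcyclohexa-1,3-diene, by a catalyst-controlled anti bromohydroxylation that sets both ring A stereocentres.
2. The ring A diene comes from a spiro cyclohexenone by methyl 1,2-addition and 1,4-dehydration.
3. Ring B and the spiro quaternary centre come from an enantioselective Diels–Alder reaction of an exocyclic dienone with 2-bromo-3-methylbuta-1,3-diene, which carries the vinyl bromide.
4. The dienophile comes from alpha-prime methylenation of 5,5-dimethylcyclohex-2-en-1-one; the diene comes from Markovnikov hydrobromination (bromoboration, then protonolysis) of 2-methylbut-1-en-3-yne.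
5. Ring order: ring A is bought, ring B is formed second by the cycloaddition.

Assumption: 1 and 5 are bought as catalogue items, and the antipode of the chiral acid in steps 3 and 5 is the one found by screening to give the configuration drawn (ring A = C1–C5, C6 = spiro carbon, ring B = C7–C11).

## Route

Step 1
Reactants: 1 5,5-dimethylcyclohex-2-en-1-one
Product: 4 5,5-dimethyl-6-methylidenecyclohex-2-en-1-one, via Mannich base 2 (not isolated), via trimethylammonium iodide 3 (not isolated)
Conditions: LiN(iPr)2, THF, −78 °C; [CH2=NMe2]I, −78 °C → rt; MeI, Et2O/CH2Cl2, rt; aq. NaHCO3, CH2Cl2, rt; used at once, kept cold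
Reagents that add atoms: N,N-dimethylmethyleneiminium iodide (Eschenmoser's salt), C=[N+](C)C.[I-]
Why: Kinetic deprotonation of the enone at C6 gives the cross-conjugated lithium enolate, which is aminomethylated (Mannich reaction), and N-methylation followed by mild-base Hofmann-type (E1cB) loss of trimethylamine gives the exocyclic enone; no stereocentre is formed.

Step 2
Reactants: 5 2-methylbut-1-en-3-yne
Product: 7 2-bromo-3-methylbuta-1,3-diene, via alkenylborane 6 (not isolated)
Conditions: B-bromo-9-BBN, CH2Cl2, 0 °C → rt; AcOH, 0 °C → rt; distilled onto BHT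
Reagents that add atoms: B-bromo-9-borabicyclo[3.3.1]nonane, BrB1C2CCCC1CCC2
Why: Syn bromoboration of the terminal alkyne puts bromine on the internal carbon and leaves the 1,1-disubstituted alkene alone, and acetic acid protonolysis of the alkenyl C–B bond gives the 2-bromodiene (haloboration–protodeboronation, a net Markovnikov hydrobromination).

Step 3
Reactants: 4 5,5-dimethyl-6-methylidenecyclohex-2-en-1-one, 7 2-bromo-3-methylbuta-1,3-diene
Product: 8 (6R)-8-bromo-5,5,9-trimethylspiro[5.5]undeca-2,8-dien-1-one
Conditions: chiral imidodiphosphorimidate Brønsted acid (IDPi; two 3,3'-bis[3,5-bis(trifluoromethyl)phenyl]-BINOL units, N-triflyl groups; 5 mol%), 7 (3 equiv), CH2Cl2, −40 °C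
Reagents that add atoms: none
Why: Chiral-acid-catalysed Diels–Alder reaction of an exocyclic enone, in which the confined anion exposes one face of the protonated exocyclic methylene and so sets the spiro quaternary centre, while the asynchronous transition state places the allyl-cation charge on the methyl-bearing diene carbon (methyl stabilises a cation better than bromine), so the CH2 next to C(Me) bonds to the exocyclic CH2 and bromine ends up 1,3 to the spiro carbon; the endocyclic enone alkene is a much poorer dienophile.

Step 4
Reactants: 8 (6R)-8-bromo-5,5,9-trimethylspiro[5.5]undeca-2,8-dien-1-one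
Product: 10 (6S)-8-bromo-1,5,5,9-tetramethylspiro[5.5]undeca-1,3,8-triene, via tertiary allylic alcohol 9 (not isolated)
Conditions: MeMgBr, LaCl3·2LiCl (30 mol%), THF, 0 °C; aq. NH4Cl; crude, p-TsOH·H2O (5 mol%), PhMe, 4 Å MS, 40 °C
Reagents that add atoms: methylmagnesium bromide, C[Mg]Br
Why: Lanthanide-promoted Grignard 1,2-addition to the hindered enone (no alpha hydrogens; the alkenyl bromide is inert to MeMgBr) gives the tertiary allylic alcohol, whose C1 epimers converge in the acid-catalysed E1 dehydration through the methyl-substituted allyl cation to the endocyclic diene, which is locked between two quaternary carbons; the spiro centre is untouched.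

Step 5
Reactants: 10 (6S)-8-bromo-1,5,5,9-tetramethylspiro[5.5]undeca-1,3,8-triene
Product: 11 (3S,4S,6S)-4,8-dibromo-1,5,5,9-tetramethylspiro[5.5]undeca-1,8-dien-3-ol
Conditions: NBS (1.05 equiv), H2O (3 equiv), chiral IDPi Brønsted acid (5 mol%, antipode that places Br syn to C7H2 of ring B), PhMe/CH2Cl2, −60 °C, dark
Reagents that add atoms: N-bromosuccinimide, O=C1CCC(=O)N1Br; water, O
Why: Proposed new method: a catalyst-controlled, face-selective bromohydroxylation of an unfunctionalised conjugated cyclohexadiene, in which the confined acid protonates NBS inside its chiral pocket, Br+ is delivered to the diene terminus C4 (the only site that gives the methyl-stabilised allyl cation) on the face fixed by the catalyst, and water hydrogen-bonded to the chiral anion attacks the adjacent allylic carbon C3 anti to the partly bridging bromine to give the trans (3S,4S) bromohydrin and return the proton, while any tertiary 1,4-adduct at the shielded C1 terminus re-ionises and funnels to the 1,2-product; the closest known reaction types are the racemic trans-1,2 bromohydrin formation from cyclohexa-1,3-dienes with NBS and water, chiral phosphoric acid-catalysed intermolecular bromoesterification of simple cycloalkenes, and cinchona-alkaloid-catalysed bromohydroxylation of cinnamyl alcohols.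

## Compound list

1 | 5,5-dimethylcyclohex-2-en-1-one | O=C1C=CCC(C)(C)C1 | starting material
2 | 6-[(dimethylamino)methyl]-5,5-dimethylcyclohex-2-en-1-one (racemic Mannich base) | CN(C)CC1C(=O)C=CCC1(C)C | intermediate
3 | 1-(6,6-dimethyl-2-oxocyclohex-3-en-1-yl)-N,N,N-trimethylmethanaminium iodide (racemic) | C[N+](C)(C)CC1C(=O)C=CCC1(C)C.[I-] | intermediate
4 | 5,5-dimethyl-6-methylidenecyclohex-2-en-1-one | C=C1C(=O)C=CCC1(C)C | intermediate
5 | 2-methylbut-1-en-3-yne | C=C(C)C#C | starting material
6 | 9-[(1Z)-2-bromo-3-methylbuta-1,3-dien-1-yl]-9-borabicyclo[3.3.1]nonane | C=C(C)/C(Br)=C/B1C2CCCC1CCC2 | intermediate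
7 | 2-bromo-3-methylbuta-1,3-diene | C=C(C)C(Br)=C | intermediate
8 | (6R)-8-bromo-5,5,9-trimethylspiro[5.5]undeca-2,8-dien-1-one | O=C1C=CCC(C)(C)[C@]12CCC(C)=C(Br)C2 | intermediate
9 | (1RS,6R)-8-bromo-1,5,5,9-tetramethylspiro[5.5]undeca-2,8-dien-1-ol (both C1 epimers) | CC1(O)C=CCC(C)(C)[C@]12CCC(C)=C(Br)C2 | intermediate
10 | (6S)-8-bromo-1,5,5,9-tetramethylspiro[5.5]undeca-1,3,8-triene | CC1=CC=CC(C)(C)[C@]12CCC(C)=C(Br)C2 | intermediate
11 | (3S,4S,6S)-4,8-dibromo-1,5,5,9-tetramethylspiro[5.5]undeca-1,8-dien-3-ol (OH and Br trans; Br on the face of ring A that carries C7H2 of ring B) | CC1=C[C@H](O)[C@@H](Br)C(C)(C)[C@]12CCC(C)=C(Br)C2 | target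

## Step count and risks

Total step count: 5. Longest linear sequence: 4 steps (steps 1, 3, 4, 5 from compound 1); step 2 is a one-step side branch.

Steps most likely to fail:

**Step 5 (the new bromohydroxylation).** The risks are weak face control by the catalyst, competing 1,4-addition, and acid ionisation of the allylic alcohol product. The fallback uses only known reactions and builds the bromohydrin from an enone. It sets out from 9, obtained by stopping step 4 before the acid treatment.
- Babler–Dauben oxidative transposition with [C5H5NH][CrO3Cl] in CH2Cl2 gives (6R)-8-bromo-1,5,5,9-tetramethylspiro[5.5]undeca-1,8-dien-3-one F3.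
- Kinetic alpha-prime deprotonation with LiN(SiMe3)2 in THF at −78 °C and quenching with NBS gives (4S,6S)-4,8-dibromo-1,5,5,9-tetramethylspiro[5.5]undeca-1,8-dien-3-one F4.
- Any accompanying (4R,6S)-4,8-dibromo-1,5,5,9-tetramethylspiro[5.5]undeca-1,8-dien-3-one F5 is separated on silica and recycled by HBr/AcOH equilibration.
- Reduction with iBu2AlH at −78 °C delivers hydride anti to the C–Br bond and gives the cis bromohydrin (3R,4S,6S)-4,8-dibromo-1,5,5,9-tetramethylspiro[5.5]undeca-1,8-dien-3-ol F6.
- Mitsunobu reaction (PhCO2H, PPh3, DIAD, THF) makes the C3–O bond with inversion and gives (3S,4S,6S)-4,8-dibromo-1,5,5,9-tetramethylspiro[5.5]undeca-1,8-dien-3-yl benzoate F7.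
- Base-free ester cleavage with iBu2AlH at −78 °C avoids epoxide closure of the trans bromohydrin, and the sequence comes back to the route at 11.

**Step 3 (asymmetric Diels–Alder with a bromodiene).** The diene is less nucleophilic than isoprene and may react slowly, or with lower enantioselectivity, in the confined acid. The fallback replaces asymmetric catalysis by racemic cycloaddition and resolution. It sets out from 4 and 7. EtAlCl2 in CH2Cl2 at −78 → −20 °C promotes the same methyl-directed cycloaddition and gives 8 as the racemate with its enantiomer (6S)-8-bromo-5,5,9-trimethylspiro[5.5]undeca-2,8-dien-1-one F1. The two are separated by preparative chromatography on a chiral stationary phase, and the route is rejoined at 8. This does not cure a regiochemistry failure, which I consider the less likely problem.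

**Step 4 (one-pot addition and cationic dehydration).** The risks are the exocyclic diene isomer and skeletal rearrangement of the allyl cation next to the spiro centre. The fallback builds the diene regiospecifically with no cation. It sets out from 8. KN(SiMe3)2 in THF at −78 °C removes the only acidic proton (C4–H, gamma) to give the extended dienolate. This is trapped on oxygen with PhNTf2 as (6R)-8-bromo-5,5,9-trimethylspiro[5.5]undeca-1,3,8-trien-1-yl trifluoromethanesulfonate F2. Me2CuLi in THF at −20 °C then replaces the triflate by methyl faster than it touches the hindered tetrasubstituted alkenyl bromide, and the sequence comes back to the route at 10.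

## Further compounds

F1 | step 3 | (6S)-8-bromo-5,5,9-trimethylspiro[5.5]undeca-2,8-dien-1-one | O=C1C=CCC(C)(C)[C@@]12CCC(C)=C(Br)C2
F2 | step 4 | (6R)-8-bromo-5,5,9-trimethylspiro[5.5]undeca-1,3,8-trien-1-yl trifluoromethanesulfonate | O=S(=O)(OC1=CC=CC(C)(C)[C@]12CCC(C)=C(Br)C2)C(F)(F)F
F3 | step 5 | (6R)-8-bromo-1,5,5,9-tetramethylspiro[5.5]undeca-1,8-dien-3-one | CC1=CC(=O)CC(C)(C)[C@]12CCC(C)=C(Br)C2
F4 | step 5 | (4S,6S)-4,8-dibromo-1,5,5,9-tetramethylspiro[5.5]undeca-1,8-dien-3-one | CC1=CC(=O)[C@@H](Br)C(C)(C)[C@]12CCC(C)=C(Br)C2
F5 | step 5 | (4R,6S)-4,8-dibromo-1,5,5,9-tetramethylspiro[5.5]undeca-1,8-dien-3-one | CC1=CC(=O)[C@H](Br)C(C)(C)[C@]12CCC(C)=C(Br)C2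
F6 | step 5 | (3R,4S,6S)-4,8-dibromo-1,5,5,9-tetramethylspiro[5.5]undeca-1,8-dien-3-ol | CC1=C[C@@H](O)[C@@H](Br)C(C)(C)[C@]12CCC(C)=C(Br)C2
F7 | step 5 | (3S,4S,6S)-4,8-dibromo-1,5,5,9-tetramethylspiro[5.5]undeca-1,8-dien-3-yl benzoate | CC1=C[C@H](OC(=O)c3ccccc3)[C@@H](Br)C(C)(C)[C@]12CCC(C)=C(Br)C2
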